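1. With time, [J] rises in the runs so far, within the scatter: G and Z start as solids with none in solution, and the early readings lie low, like a lag (induction period). You asked for a quick number and guessed that the clock counts for more than the charges, so here is my reckoning for the flask below.

| flask | G | Z | remark | time |
|---|---|---|---|---|
| dawn | 0.20 M | 0.60 equiv | run made earlier |  |
| summer | 0.20 M | 0.90 equiv | run made earlier |  |
| autumn | 0.30 M | 1.2 equiv | run made earlier |  |
| flask | 0.20 M | 1.20 equiv |  | 15 min |

- dawn (time / min: J / %): 1.50: 1; 4.00: 4; 8.00: 12; 12.0: 21
- summer (time / min: J / %): 1.00: 0; 2.00: 3; 5.00: 5; 12.0: 27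
- autumn (time / min: J / %): 1.50: 3; 4.00: 8; 8.00: 7; 12.0: 16

(scatter of a reading: 2 percentage points)

- solid, in amounts per volume of the solution: G, Z
- at the start none of G is in solution
- at the start none of Z is in solution

- how much J there is at 15 min, in percent of the G charged
- the change that raises the amount of J at 15 min, in percent of the G charged most ("none" if none brings more than 2 percentage points) (south-east / west / east / north-east / none)
- amount of J at 15 min, in percent of the G charged, after east

- south-east: doubling the dissolution coefficient of G, all else as stated
- west: doubling the solubility of Z, all else as stated
- east: doubling the solubility of G, all else as stated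
- north-east: doubling the dissolution coefficient of Z, all else as stated

2. Late end: at 12.0 min, [J] reads 0.0420 M in dawn and 0.0540 M in summer, and the three runs average 0.0480 M.

3. Dawn gains 0.004250 M/min from 4.00 min onward: this is the late rate, the [J] gained per minute past the lag. It is a reading and carries the scatter.

4. Early end: traced back, the dawn line meets zero at 2.12 min.

5. Join: adding 3.00 min at the late rate to the average gives me 30.4% of the G charged.

6. The forecast differs a little from my number: 32% (27% to 37%), best west, and 54% (38% to 66%) after east, reasoning: “Doubling either solubility should roughly double the rate”.

7. The flask gives 33.7%, best west at 11 percentage points, and 36.4% after east, a gain of 2.7 points.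

    G ⇌ D, rate k1*(cs1 - [D]) while solid is left; crystals form when [D] > cs1 (solubility = 39.0 mM, k = 0.0864 /s)
    Z ⇌ Q, rate k2*(cs2 - [Q]) while solid is left; crystals form when [Q] > cs2 (solubility = 0.160 M, k = 0.00378 /s)
    D + Q → J (k = 0.0325 /M/s)
    J ⇌ X (K = 0.670, k = 0.00391 /s)
    2 D → E (k = 0.0123 /M/s)

8. From 7.50 min to 15.0 min this flask gains 0.005160 M/min, faster than the late rate of 0.00425 M/min read from dawn. Carried to the same flask read at 10 min, the late rate gives 19.8%, and that flask holds 20.7% of J. At 4.74 min this flask makes J 3.30 times faster than it uses it up, each step taken net. At 15.0 min in this flask, D is made and used up in the ratio 0.999, each step taken net, with 18.5% of the G charged standing as D.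

The runs come from a simulation for substances that don't exist; the scatter is artificial.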